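## The problem

Numbering used throughout: ring B is C1–C4 (side chain on C1, methyl on C4); ring A is C4a, C5 (OH), C6 (OH), C7 (CO2H), C8 (H), C8a; the chain is C11–C16 with methyls on C11 and C15 and the caffeate oxygen on C16.

The target is a 1,4-trans tetralin whose aromatic ring is a fully substituted 2,3-dihydroxybenzoic acid with a single hydrogen at C8. It has four stereocentres: C1 and C4 on ring B, C11 next to C1, and C15, which is too remote for substrate control and must come from the chiral pool. The C4 centre is peri to the C5 oxygen, so any C4 substituent other than hydrogen sits pseudoaxial. This has a consequence for every ring closure onto C1: the closure places the C1 side chain pseudoequatorial, which is cis to the pseudoaxial C4 group, because on a tetralin pseudoaxial/pseudoequatorial at C1/C4 is the cis arrangement. A 1,4-trans pattern therefore arises only when a carbon nucleophile enters C4 (or C1) along the axial direction on an existing ring, and this fixes the order in which C1 and C4 can be set. The two catechols, the salicylic acid and the caffeate ester (base-labile, a Michael acceptor, reducible) will not survive organolithiums, BBr3 or hydrogenation, so those operations must come before the esterification and the last unmasking must be neutral. The enabling feature is that C8a bears C1 while its neighbour C8 bears only hydrogen. An aryne across C8–C8a can therefore take up C1 and one hydrogen from a 4-methylpent-3-enyl chain hung on C4a through C4, closing ring B and leaving an isopropenyl group as the handle for C11–C16.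

## Retrosynthesis

**Unmasking (34 ⇒ 33).** Five O–allyl bonds are cut last: both catechols and the C7 acid of 34 are carried as allyl ethers and an allyl ester in 33. One neutral palladium-catalysed step then releases all five acidic groups without touching the caffeate ester or its alkene. Hydrogenolysis, strong acid or strong base would each endanger the ester.

**Ester bond (33 ⇒ 29 + 32).** The C16–O acyl bond is cut to give alcohol 29 and 3,4-bis(allyloxy)cinnamic acid 32, made in two steps from caffeic acid 30. The forward step is a plain carbodiimide esterification of a primary alcohol. It is placed after all strongly basic and Lewis-acidic chemistry.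

**Protecting-group exchange (29 ⇒ 28 ⇒ 27).** The O–allyl bonds of 29 go back to the free catechol acid 28 and from there to dimethyl ether 27. Methyl ethers are needed earlier because they direct lithiation and survive the aryne, but they cannot be removed once the caffeate is present. Alkylation with carbonate base touches only the acid and the phenols, so the C16 hydroxyl of 28 is left free for the esterification without a separate protecting group.

**C7–CO2H bond (27 ⇒ 25).** C7 is the only position ortho to a methoxy group in 25. Directed lithiation and carboxylation is therefore regiochemically unambiguous, whereas electrophilic substitution would go to C8, para to the C5 oxygen.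

**C4–CH3 bond (25 ⇒ 24).** The methyl group is disconnected from C4 to give benzylic alcohol 24. In the forward sense a methyl nucleophile adds to the C5-methoxy-stabilised C4 cation along the axial direction, opposite the C1 chain, which gives the trans relationship. This cut is preferred to carrying the methyl group through the ring closure, where the same conformational preference would give the cis isomer. The oxygen at C4 then serves twice, as control element for C1 and as leaving group.

**C12–C13 bond and C11 (24 ⇒ 23 ⇒ 22 ⇒ 17 + 21; 17 ⇒ 16).** Desilylation of 23 and reduction of alkene 22 lead back to boronate 17 and alkenyl iodide 21. Boronate 17 comes from isopropenyl tetralin 16 by catalyst-controlled hydroboration, which sets C11 without relying on the weak bias of C1. Iodide 21 carries C15 from Roche ester 18 through 19 and 20.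

**Key cut, C1–C8a and C8–H (16 ⇒ 14 through aryne 15).** Ring B is opened between C1 and C8a and the C8 hydrogen is returned to a methyl group of a prenyl terminus. A cationic closure onto C8a would also form this bond, but it needs acid, leaves no alkene handle and offers no control. The aryne–ene reaction is neutral and delivers the isopropenyl group directly. The precursor 14 is an acyclic 2-silylaryl triflate with one stereocentre. The forward step must give ene rather than [2+2] products and must place C1 cis to the C4 oxygen.

**Aryne precursor (14 ⇒ 12 ⇒ 9 ⇒ 8 ⇒ 7 ⇒ 2 + 4).** The triflate and the C8 silyl group come from one isopropyl carbamate, used twice as a directing group and then converted into the triflate. The C4–C4a bond comes from acylation of lithiated carbamate 2, made from phenol 1, with Weinreb amide 4, made from acid 3. Asymmetric reduction of ketone 7 sets the C4 oxygen centre (8), which is protected as silyl ether 9.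

## Roads not taken

Alternative 1: The cut is the transannular C4a–C8a bond of a ten-membered ring. The macrocyclic diynyl β-keto ester A1 would enolise to a cyclic enediyne and cycloaromatise, closing rings A and B at once to give hydroxy ester A2 after hydrogen-atom transfer to C5 and C8. Its merits are real. Both ring-B stereocentres are set on an open chain, so the 1,4-trans relationship is free of the peri effect that constrains the chosen plan, and the C7 ester and C6 oxygen arrive in place. Its weak points are that A2 has hydrogen at C5, so the C5 oxygen must be introduced afterwards at the most hindered position of the ring. The diradical intermediate also sits beside allylic and benzylic hydrogens at C1 and C4 that it can abstract, and a strained ten-membered diyne with two stereocentres is a long synthesis in itself. The chosen plan sets against this a C5 oxygen present from the start, a seven-step acyclic precursor and a closure at room temperature without radicals.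

Alternative 2: The cut is at C11, with no ring formed. A trans vinyl tetralin A3 would undergo zirconium-catalysed methylalumination and the resulting C12 alane would be cross-coupled in the same pot with alkenyl iodide 21 to give A4. For the C11–C13 region this is better than the chosen plan: one pot makes the C11 methyl bond, the C11 centre and the C12–C13 bond, against two steps (9 and 13) here. It does nothing, however, for ring B or the 1,4-trans problem, which are pushed into the synthesis of A3. Methylalumination of a vinyl group on a branched benzylic carbon is also slow and less selective than on unbranched alkenes. The chosen plan has the advantage that its ring closure delivers the isopropenyl handle directly and that hydroboration of 2-substituted propenes with a branched substituent is the favourable case for the copper catalyst.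

Alternative 3: The cuts are C4a–C8a and C7–C8. An open-chain 2-pyrone A5 with a terminal alkyne four carbons from the ring would undergo intramolecular [4+2] cycloaddition and lose its lactone bridge to give A6, with rings A and B closed together and every ring-A substituent in place. In stereochemical certainty it is as good as or better than the chosen plan, since all four centres are set on an open chain and the C7 carboxyl needs no late lithiation. Its weak points are the fully substituted, electron-rich pyrone, which is hard to make and unreactive toward an unactivated alkyne, and the high temperature this implies. Under those conditions the C4 centre, attached to the pyrone at its vinylogous α-position, is at risk of epimerisation. The whole chain with four stereocentres must also be assembled before the key step is tested. The chosen plan tests its key step after seven linear steps under mild fluoride conditions and builds on commercial fragments.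

Key step: step 8

Remark: 5-methylhex-4-enoic acid (3) is treated as a purchasable acid; if it has to be made, orthoester Claisen rearrangement of 2-methylbut-3-en-2-ol followed by saponification gives it in two steps.

Remark: in step 9 the ligand is used as the enantiomer that directs hydride to the Re face of C11.

## Route

Step 1
Reactants: 1 3,4-dimethoxyphenol
Product: 2 3,4-dimethoxyphenyl propan-2-ylcarbamate
Conditions: iPrNCO, Et3N (cat.), CH2Cl2, rt
Reagents that add atoms: isopropyl isocyanate CC(C)N=C=O
Why: Addition of the phenol to the isocyanate (carbamoylation) installs a directing group that can later be removed under mild base and exchanged for triflate.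

Step 2
Reactants: 3 5-methylhex-4-enoic acid
Product: 4 N-methoxy-N,5-dimethylhex-4-enamide
Conditions: CDI, CH2Cl2, rt; MeNH(OMe)·HCl
Reagents that add atoms: N,O-dimethylhydroxylamine hydrochloride CNOC.Cl
Why: Weinreb amide formation through the acyl imidazolide; the trisubstituted alkene is untouched.

Step 3
Reactants: 2 3,4-dimethoxyphenyl propan-2-ylcarbamate; 4 N-methoxy-N,5-dimethylhex-4-enamide
Product: 7 3,4-dimethoxy-2-(5-methylhex-4-enoyl)phenyl propan-2-ylcarbamate, via N-silyl carbamate 5 (not isolated), via aryllithium 6 (not isolated)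
Conditions: TBSOTf, TMEDA, Et2O, 0 °C to rt; n-BuLi, TMEDA, −78 °C; 4, −78 to 0 °C; aq. NH4Cl
Reagents that add atoms: none
Why: Directed ortho-metalation of the carbamate, whose N–H is masked in the flask as the N-silyl derivative, removes the hydrogen flanked by the carbamate and the C3 methoxy group at −78 °C, where the anionic Fries shift is slow; acylation by the Weinreb amide stops at the ketone through the chelated tetrahedral adduct.

Step 4
Reactants: 7 3,4-dimethoxy-2-(5-methylhex-4-enoyl)phenyl propan-2-ylcarbamate
Product: 8 2-[(1S)-1-hydroxy-5-methylhex-4-en-1-yl]-3,4-dimethoxyphenyl propan-2-ylcarbamate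
Conditions: (R)-2-methyl-CBS-oxazaborolidine (20 mol %), BH3·SMe2, THF, −20 °C; MeOH
Reagents that add atoms: none
Why: Corey–Bakshi–Shibata reduction, in which the twisted, doubly ortho-substituted aryl group is the large substituent and the primary alkyl chain the small one, so the (R)-catalyst should give the (S)-carbinol that becomes the C4 oxygen centre.

Step 5
Reactants: 8 2-[(1S)-1-hydroxy-5-methylhex-4-en-1-yl]-3,4-dimethoxyphenyl propan-2-ylcarbamate
Product: 9 2-[(1S)-1-(tert-butyldimethylsilyloxy)-5-methylhex-4-en-1-yl]-3,4-dimethoxyphenyl propan-2-ylcarbamate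
Conditions: TBSOTf, 2,6-lutidine, CH2Cl2, −78 to 0 °C
Reagents that add atoms: tert-butyldimethylsilyl trifluoromethanesulfonate CC(C)(C)[Si](C)(C)OS(=O)(=O)C(F)(F)F
Why: Silylation under buffered, non-basic conditions protects the ionisable benzylic alcohol and prevents carbamoyl transfer to the neighbouring oxygen.

Step 6
Reactants: 9 2-[(1S)-1-(tert-butyldimethylsilyloxy)-5-methylhex-4-en-1-yl]-3,4-dimethoxyphenyl propan-2-ylcarbamate
Product: 12 2-[(1S)-1-(tert-butyldimethylsilyloxy)-5-methylhex-4-en-1-yl]-3,4-dimethoxy-6-(trimethylsilyl)phenyl propan-2-ylcarbamate, via N-silyl carbamate 10 (not isolated), via aryllithium 11 (not isolated)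
Conditions: TBSOTf, TMEDA, Et2O, 0 °C to rt; n-BuLi, TMEDA, −78 °C; TMSCl, −78 °C to rt; aq. NaHCO3
Reagents that add atoms: chlorotrimethylsilane C[Si](C)(C)Cl
Why: Second directed ortho-metalation of the same carbamate; the only hydrogen ortho to it is the one on the future C8, and the tertiary benzylic C–H is too hindered to compete at −78 °C.

Step 7
Reactants: 12 2-[(1S)-1-(tert-butyldimethylsilyloxy)-5-methylhex-4-en-1-yl]-3,4-dimethoxy-6-(trimethylsilyl)phenyl propan-2-ylcarbamate
Product: 14 2-[(1S)-1-(tert-butyldimethylsilyloxy)-5-methylhex-4-en-1-yl]-3,4-dimethoxy-6-(trimethylsilyl)phenyl trifluoromethanesulfonate, via phenol 13 (not isolated)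
Conditions: DBU, Et2NH, MeCN, 40 °C; then PhNTf2, rt to 40 °C
Reagents that add atoms: N-phenylbis(trifluoromethanesulfonimide) O=S(=O)(N(c1ccccc1)S(=O)(=O)C(F)(F)F)C(F)(F)F
Why: E1cB cleavage of the N–H carbamate (the isocyanate is expelled and trapped by Et2NH), which is insensitive to the two ortho substituents, followed by triflation of the phenoxide in the same flask; the standard route to 2-silylaryl triflates.

Step 8
Reactants: 14 2-[(1S)-1-(tert-butyldimethylsilyloxy)-5-methylhex-4-en-1-yl]-3,4-dimethoxy-6-(trimethylsilyl)phenyl trifluoromethanesulfonate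
Product: 16 (1S,4S)-4-(tert-butyldimethylsilyloxy)-5,6-dimethoxy-1-(prop-1-en-2-yl)-1,2,3,4-tetrahydronaphthalene (1,4-cis), via aryne 15 (not isolated)
Conditions: CsF (3 equiv), MeCN (0.01 M), rt
Reagents that add atoms: none
Why: Fluoride attacks the trimethylsilyl group and triflate leaves, giving aryne 15 (C8≡C8a), whose in-plane π bond reacts with the tethered trisubstituted alkene in a concerted, asynchronous ene reaction: C8a bonds to C1, a hydrogen of the C11 methyl group trans to the tether moves to C8, and the double bond shifts to C11=C12. The closest known reaction type is the intramolecular aryne–ene reaction of 2-silylaryl triflates with tethered prenyl-type alkenes, which gives isopropenyl-substituted benzo-fused six-membered rings. Ring B closes as a six-membered ring by bonding of the aryne carbon to the near alkene carbon (exo with respect to the alkene) through a half-chair in which C2 and C3 lie on opposite sides of the arene plane. The new C1 centre is controlled by the C4 silyloxy group: the C5 methoxy group holds C4–H in the arene plane and the silyloxy group pseudoaxial, while hydrogen delivery to C8 requires C11 to sit pseudoequatorial beside C8, so the isopropenyl group ends on the face of the C4 oxygen (1,4-cis, 1S from 4S). The step needs ene selectivity over [2+2] addition and over capture of the aryne by fluoride or solvent, which the six allylic hydrogens of the prenyl terminus and high dilution secure. It also needs the benzylic silyl ether to survive fluoride, for which anhydrous CsF at room temperature is chosen.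

Step 9
Reactants: 16 (1S,4S)-4-(tert-butyldimethylsilyloxy)-5,6-dimethoxy-1-(prop-1-en-2-yl)-1,2,3,4-tetrahydronaphthalene
Product: 17 2-{(2S)-2-[(1S,4S)-4-(tert-butyldimethylsilyloxy)-5,6-dimethoxy-1,2,3,4-tetrahydronaphthalen-1-yl]propyl}-4,4,5,5-tetramethyl-1,3,2-dioxaborolane
Conditions: CuCl (5 mol %), DTBM-SEGPHOS (6 mol %, enantiomer chosen for the drawn C11 configuration), KOtBu (10 mol %), HBpin, THF, rt
Reagents that add atoms: pinacolborane CC1(C)OBOC1(C)C
Why: Copper hydride-catalysed enantioselective hydroboration of a 1,1-disubstituted alkene: ligand-controlled hydrocupration places hydrogen on the Re face of C11 and copper on C12, and exchange with HBpin gives the primary boronate, so C11 (S) is set by the catalyst and not by the weak bias of C1.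

Step 10
Reactants: 18 methyl (S)-3-hydroxy-2-methylpropanoate
Product: 19 methyl (S)-3-(tert-butyldimethylsilyloxy)-2-methylpropanoate
Conditions: TBSCl, imidazole, CH2Cl2, 0 °C to rt
Reagents that add atoms: tert-butyldimethylsilyl chloride CC(C)(C)[Si](C)(C)Cl
Why: Silyl protection of the primary alcohol, which becomes the C16 oxygen; C15 is untouched.

Step 11
Reactants: 19 methyl (S)-3-(tert-butyldimethylsilyloxy)-2-methylpropanoate
Product: 20 (S)-3-(tert-butyldimethylsilyloxy)-2-methylpropanal
Conditions: iBu2AlH, CH2Cl2, −78 °C; aq. potassium sodium tartrate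
Reagents that add atoms: none
Why: Partial reduction of the ester at −78 °C through the stable tetrahedral aluminate; the aldehyde is used crude to avoid epimerisation at C15.

Step 12
Reactants: 20 (S)-3-(tert-butyldimethylsilyloxy)-2-methylpropanal
Product: 21 tert-butyl{[(2R,3E)-4-iodo-2-methylbut-3-en-1-yl]oxy}dimethylsilane
Conditions: CrCl2, CHI3, THF, 0 °C
Reagents that add atoms: iodoform IC(I)I
Why: Takai olefination gives the (E)-alkenyl iodide under non-basic conditions, so the α-stereocentre (C15) is kept; the aldehyde carbon becomes C14.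

Step 13
Reactants: 17 2-{(2S)-2-[(1S,4S)-4-(tert-butyldimethylsilyloxy)-5,6-dimethoxy-1,2,3,4-tetrahydronaphthalen-1-yl]propyl}-4,4,5,5-tetramethyl-1,3,2-dioxaborolane; 21 tert-butyl{[(2R,3E)-4-iodo-2-methylbut-3-en-1-yl]oxy}dimethylsilane
Product: 22 tert-butyl{[(2R,3E,6S)-6-[(1S,4S)-4-(tert-butyldimethylsilyloxy)-5,6-dimethoxy-1,2,3,4-tetrahydronaphthalen-1-yl]-2-methylhept-3-en-1-yl]oxy}dimethylsilane
Conditions: Pd(OAc)2 (5 mol %), RuPhos (10 mol %), KOH (aq.), THF, 70 °C
Reagents that add atoms: none
Why: B-alkyl Suzuki–Miyaura coupling of a primary alkyl pinacol boronate with an alkenyl iodide forms C12–C13 with retention of alkene geometry; no stereocentre takes part.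

Step 14
Reactants: 22 tert-butyl{[(2R,3E,6S)-6-[(1S,4S)-4-(tert-butyldimethylsilyloxy)-5,6-dimethoxy-1,2,3,4-tetrahydronaphthalen-1-yl]-2-methylhept-3-en-1-yl]oxy}dimethylsilane
Product: 23 tert-butyl{[(2R,6S)-6-[(1S,4S)-4-(tert-butyldimethylsilyloxy)-5,6-dimethoxy-1,2,3,4-tetrahydronaphthalen-1-yl]-2-methylheptyl]oxy}dimethylsilane
Conditions: 2-nitrobenzenesulfonohydrazide, Et3N, CH2Cl2, rt
Reagents that add atoms: none
Why: Diimide reduction transfers H2 in a concerted, metal-free step, so the double bond cannot migrate toward C15 and the benzylic C4–O bond cannot be hydrogenolysed.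

Step 15
Reactants: 23 tert-butyl{[(2R,6S)-6-[(1S,4S)-4-(tert-butyldimethylsilyloxy)-5,6-dimethoxy-1,2,3,4-tetrahydronaphthalen-1-yl]-2-methylheptyl]oxy}dimethylsilane
Product: 24 (1S,4S)-4-[(2S,6R)-7-hydroxy-6-methylheptan-2-yl]-7,8-dimethoxy-1,2,3,4-tetrahydronaphthalen-1-ol (route numbering: C4 hydroxyl cis to the C1 chain)
Conditions: Bu4NF, THF, rt to 40 °C
Reagents that add atoms: none
Why: Fluoride desilylation of both silyl ethers under conditions that do not ionise the benzylic alcohol.

Step 16
Reactants: 24 (1S,4S)-4-[(2S,6R)-7-hydroxy-6-methylheptan-2-yl]-7,8-dimethoxy-1,2,3,4-tetrahydronaphthalen-1-ol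
Product: 25 (2R,6S)-6-[(1S,4R)-5,6-dimethoxy-4-methyl-1,2,3,4-tetrahydronaphthalen-1-yl]-2-methylheptan-1-ol
Conditions: AlMe3 (6 equiv), CH2Cl2, −78 °C to rt
Reagents that add atoms: trimethylaluminium C[Al](C)C
Why: Lewis-acid-mediated SN1 methylation of an electron-rich secondary benzylic alcohol: the aluminium alkoxide ionises to the C5-methoxy-stabilised cation, and methyl enters C4 axially on the face opposite both the pseudoaxial C1 chain and the departing oxygen, giving the pseudoaxial methyl group that the peri effect favours and hence the 1,4-trans (4R) centre; the primary aluminium alkoxide at C16 cannot ionise.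

Step 17
Reactants: 25 (2R,6S)-6-[(1S,4R)-5,6-dimethoxy-4-methyl-1,2,3,4-tetrahydronaphthalen-1-yl]-2-methylheptan-1-ol
Product: 27 (5R,8S)-8-[(2S,6R)-7-hydroxy-6-methylheptan-2-yl]-3,4-dimethoxy-5-methyl-5,6,7,8-tetrahydronaphthalene-2-carboxylic acid, via dilithio species 26 (not isolated)
Conditions: n-BuLi (3.5 equiv), TMEDA, Et2O, 0 °C to rt; CO2, −78 °C; aq. HCl
Reagents that add atoms: carbon dioxide O=C=O
Why: Directed ortho-metalation of a veratrole-type arene followed by carboxylation; C7 is the only position ortho to a methoxy group and the C16 hydroxyl is carried as its lithium alkoxide.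

Step 18
Reactants: 27 (5R,8S)-8-[(2S,6R)-7-hydroxy-6-methylheptan-2-yl]-3,4-dimethoxy-5-methyl-5,6,7,8-tetrahydronaphthalene-2-carboxylic acid
Product: 28 (5R,8S)-3,4-dihydroxy-8-[(2S,6R)-7-hydroxy-6-methylheptan-2-yl]-5-methyl-5,6,7,8-tetrahydronaphthalene-2-carboxylic acid
Conditions: BBr3 (5 equiv), CH2Cl2, −78 to 0 °C; MeOH, H2O
Reagents that add atoms: none
Why: BBr3 cleavage of both aryl methyl ethers, the C6 ether assisted by the neighbouring carboxyl group; at or below 0 °C the primary alcohol should stay as its borate ester and return on hydrolysis.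

Step 19
Reactants: 28 (5R,8S)-3,4-dihydroxy-8-[(2S,6R)-7-hydroxy-6-methylheptan-2-yl]-5-methyl-5,6,7,8-tetrahydronaphthalene-2-carboxylic acid
Product: 29 prop-2-en-1-yl (5R,8S)-8-[(2S,6R)-7-hydroxy-6-methylheptan-2-yl]-5-methyl-3,4-bis(prop-2-en-1-yloxy)-5,6,7,8-tetrahydronaphthalene-2-carboxylate
Conditions: allyl bromide (3.5 equiv), K2CO3, DMF, 50 °C, degassed
Reagents that add atoms: allyl bromide C=CCBr
Why: Williamson alkylation in which carbonate deprotonates only the carboxylic acid and the two phenols, so the aliphatic C16 hydroxyl stays free for the esterification.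

Step 20
Reactants: 30 caffeic acid
Product: 31 prop-2-en-1-yl (2E)-3-[3,4-bis(prop-2-en-1-yloxy)phenyl]prop-2-enoate
Conditions: allyl bromide (3.5 equiv), K2CO3, DMF, 50 °C
Reagents that add atoms: allyl bromide C=CCBr
Why: Exhaustive O-alkylation of the two phenols and the carboxylic acid.

Step 21
Reactants: 31 prop-2-en-1-yl (2E)-3-[3,4-bis(prop-2-en-1-yloxy)phenyl]prop-2-enoate
Product: 32 (2E)-3-[3,4-bis(prop-2-en-1-yloxy)phenyl]prop-2-enoic acid
Conditions: LiOH, THF/MeOH/H2O, rt; aq. HCl
Reagents that add atoms: none
Why: Saponification of the allyl ester; the aryl allyl ethers are stable to hydroxide.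

Step 22
Reactants: 29 prop-2-en-1-yl (5R,8S)-8-[(2S,6R)-7-hydroxy-6-methylheptan-2-yl]-5-methyl-3,4-bis(prop-2-en-1-yloxy)-5,6,7,8-tetrahydronaphthalene-2-carboxylate; 32 (2E)-3-[3,4-bis(prop-2-en-1-yloxy)phenyl]prop-2-enoic acid
Product: 33 prop-2-en-1-yl (5R,8S)-8-[(2S,6R)-7-({(2E)-3-[3,4-bis(prop-2-en-1-yloxy)phenyl]prop-2-enoyl}oxy)-6-methylheptan-2-yl]-5-methyl-3,4-bis(prop-2-en-1-yloxy)-5,6,7,8-tetrahydronaphthalene-2-carboxylate
Conditions: EDC·HCl, DMAP, CH2Cl2, 0 °C to rt
Reagents that add atoms: none
Why: Steglich esterification of the only free hydroxyl group with the protected cinnamic acid; no stereocentre is involved.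

Step 23
Reactants: 33 prop-2-en-1-yl (5R,8S)-8-[(2S,6R)-7-({(2E)-3-[3,4-bis(prop-2-en-1-yloxy)phenyl]prop-2-enoyl}oxy)-6-methylheptan-2-yl]-5-methyl-3,4-bis(prop-2-en-1-yloxy)-5,6,7,8-tetrahydronaphthalene-2-carboxylate
Product: 34 (5R,8S)-8-[(2S,6R)-7-{[(2E)-3-(3,4-dihydroxyphenyl)prop-2-enoyl]oxy}-6-methylheptan-2-yl]-3,4-dihydroxy-5-methyl-5,6,7,8-tetrahydronaphthalene-2-carboxylic acid
Conditions: Pd(PPh3)4 (10 mol %), PhNHMe, THF, rt, degassed
Reagents that add atoms: none
Why: Tsuji–Trost deallylation: zerovalent palladium ionises the four aryl allyl ethers and the allyl ester, and N-methylaniline traps the allyl groups; the neutral conditions spare the caffeate ester, its alkene and both catechols.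

## Compound list

1 | 3,4-dimethoxyphenol | COc1ccc(O)cc1OC | starting material
2 | 3,4-dimethoxyphenyl propan-2-ylcarbamate | CC(C)NC(=O)Oc1ccc(OC)c(OC)c1 | intermediate
3 | 5-methylhex-4-enoic acid | CC(C)=CCCC(=O)O | starting material
4 | N-methoxy-N,5-dimethylhex-4-enamide | CC(C)=CCCC(=O)N(C)OC | intermediate
5 | 3,4-dimethoxyphenyl N-(tert-butyldimethylsilyl)-N-(propan-2-yl)carbamate | CC(C)N(C(=O)Oc1ccc(OC)c(OC)c1)[Si](C)(C)C(C)(C)C | intermediate
6 | 2-lithio derivative of 5 (lithium between the carbamate oxygen and the C3 methoxy group) | CC(C)N(C(=O)Oc1ccc(OC)c(OC)c1[Li])[Si](C)(C)C(C)(C)C | intermediate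
7 | 3,4-dimethoxy-2-(5-methylhex-4-enoyl)phenyl propan-2-ylcarbamate | CC(C)=CCCC(=O)c1c(OC(=O)NC(C)C)ccc(OC)c1OC | intermediate
8 | 2-[(1S)-1-hydroxy-5-methylhex-4-en-1-yl]-3,4-dimethoxyphenyl propan-2-ylcarbamate | CC(C)=CCC[C@H](O)c1c(OC(=O)NC(C)C)ccc(OC)c1OC | intermediate
9 | 2-[(1S)-1-(tert-butyldimethylsilyloxy)-5-methylhex-4-en-1-yl]-3,4-dimethoxyphenyl propan-2-ylcarbamate | CC(C)=CCC[C@H](O[Si](C)(C)C(C)(C)C)c1c(OC(=O)NC(C)C)ccc(OC)c1OC | intermediate
10 | N-(tert-butyldimethylsilyl) derivative of 9 | CC(C)=CCC[C@H](O[Si](C)(C)C(C)(C)C)c1c(OC(=O)N(C(C)C)[Si](C)(C)C(C)(C)C)ccc(OC)c1OC | intermediate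
11 | 6-lithio derivative of 10 (lithium ortho to the carbamate oxygen) | CC(C)=CCC[C@H](O[Si](C)(C)C(C)(C)C)c1c(OC(=O)N(C(C)C)[Si](C)(C)C(C)(C)C)c([Li])cc(OC)c1OC | intermediate
12 | 2-[(1S)-1-(tert-butyldimethylsilyloxy)-5-methylhex-4-en-1-yl]-3,4-dimethoxy-6-(trimethylsilyl)phenyl propan-2-ylcarbamate | CC(C)=CCC[C@H](O[Si](C)(C)C(C)(C)C)c1c(OC(=O)NC(C)C)c([Si](C)(C)C)cc(OC)c1OC | intermediate
13 | 2-[(1S)-1-(tert-butyldimethylsilyloxy)-5-methylhex-4-en-1-yl]-3,4-dimethoxy-6-(trimethylsilyl)phenol | CC(C)=CCC[C@H](O[Si](C)(C)C(C)(C)C)c1c(O)c([Si](C)(C)C)cc(OC)c1OC | intermediate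
14 | 2-[(1S)-1-(tert-butyldimethylsilyloxy)-5-methylhex-4-en-1-yl]-3,4-dimethoxy-6-(trimethylsilyl)phenyl trifluoromethanesulfonate | CC(C)=CCC[C@H](O[Si](C)(C)C(C)(C)C)c1c(OS(=O)(=O)C(F)(F)F)c([Si](C)(C)C)cc(OC)c1OC | intermediate
15 | 3-[(1S)-1-(tert-butyldimethylsilyloxy)-5-methylhex-4-en-1-yl]-4,5-dimethoxybenzyne (triple bond C8–C8a) | CC(C)=CCC[C@H](O[Si](C)(C)C(C)(C)C)C1=C(OC)C(OC)=CC#C1 | intermediate
16 | (1S,4S)-4-(tert-butyldimethylsilyloxy)-5,6-dimethoxy-1-(prop-1-en-2-yl)-1,2,3,4-tetrahydronaphthalene (1,4-cis) | C=C(C)[C@@H]1CC[C@H](O[Si](C)(C)C(C)(C)C)c2c1ccc(OC)c2OC | intermediate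
17 | 2-{(2S)-2-[(1S,4S)-4-(tert-butyldimethylsilyloxy)-5,6-dimethoxy-1,2,3,4-tetrahydronaphthalen-1-yl]propyl}-4,4,5,5-tetramethyl-1,3,2-dioxaborolane | CC1(C)OB(C[C@H](C)[C@@H]2CC[C@H](O[Si](C)(C)C(C)(C)C)c3c2ccc(OC)c3OC)OC1(C)C | intermediate
18 | methyl (S)-3-hydroxy-2-methylpropanoate | C[C@H](C(=O)OC)CO | starting material
19 | methyl (S)-3-(tert-butyldimethylsilyloxy)-2-methylpropanoate | C[C@H](C(=O)OC)CO[Si](C)(C)C(C)(C)C | intermediate
20 | (S)-3-(tert-butyldimethylsilyloxy)-2-methylpropanal | C[C@H](C=O)CO[Si](C)(C)C(C)(C)C | intermediate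
21 | tert-butyl{[(2R,3E)-4-iodo-2-methylbut-3-en-1-yl]oxy}dimethylsilane | C[C@H](/C=C/I)CO[Si](C)(C)C(C)(C)C | intermediate
22 | tert-butyl{[(2R,3E,6S)-6-[(1S,4S)-4-(tert-butyldimethylsilyloxy)-5,6-dimethoxy-1,2,3,4-tetrahydronaphthalen-1-yl]-2-methylhept-3-en-1-yl]oxy}dimethylsilane | C[C@H](/C=C/C[C@H](C)[C@@H]1CC[C@H](O[Si](C)(C)C(C)(C)C)c2c1ccc(OC)c2OC)CO[Si](C)(C)C(C)(C)C | intermediate
23 | tert-butyl{[(2R,6S)-6-[(1S,4S)-4-(tert-butyldimethylsilyloxy)-5,6-dimethoxy-1,2,3,4-tetrahydronaphthalen-1-yl]-2-methylheptyl]oxy}dimethylsilane | C[C@H](CCC[C@H](C)[C@@H]1CC[C@H](O[Si](C)(C)C(C)(C)C)c2c1ccc(OC)c2OC)CO[Si](C)(C)C(C)(C)C | intermediate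
24 | (1S,4S)-4-[(2S,6R)-7-hydroxy-6-methylheptan-2-yl]-7,8-dimethoxy-1,2,3,4-tetrahydronaphthalen-1-ol | C[C@H](CCC[C@H](C)[C@@H]1CC[C@H](O)c2c1ccc(OC)c2OC)CO | intermediate
25 | (2R,6S)-6-[(1S,4R)-5,6-dimethoxy-4-methyl-1,2,3,4-tetrahydronaphthalen-1-yl]-2-methylheptan-1-ol | C[C@H](CCC[C@H](C)[C@@H]1CC[C@@H](C)c2c1ccc(OC)c2OC)CO | intermediate
26 | C7-lithio lithium alkoxide of 25 | C[C@H](CCC[C@H](C)[C@@H]1CC[C@@H](C)c2c1cc([Li])c(OC)c2OC)CO[Li] | intermediate
27 | (5R,8S)-8-[(2S,6R)-7-hydroxy-6-methylheptan-2-yl]-3,4-dimethoxy-5-methyl-5,6,7,8-tetrahydronaphthalene-2-carboxylic acid | C[C@H](CCC[C@H](C)[C@@H]1CC[C@@H](C)c2c1cc(C(=O)O)c(OC)c2OC)CO | intermediate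
28 | (5R,8S)-3,4-dihydroxy-8-[(2S,6R)-7-hydroxy-6-methylheptan-2-yl]-5-methyl-5,6,7,8-tetrahydronaphthalene-2-carboxylic acid | C[C@H](CCC[C@H](C)[C@@H]1CC[C@@H](C)c2c1cc(C(=O)O)c(O)c2O)CO | intermediate
29 | prop-2-en-1-yl (5R,8S)-8-[(2S,6R)-7-hydroxy-6-methylheptan-2-yl]-5-methyl-3,4-bis(prop-2-en-1-yloxy)-5,6,7,8-tetrahydronaphthalene-2-carboxylate | C[C@H](CCC[C@H](C)[C@@H]1CC[C@@H](C)c2c1cc(C(=O)OCC=C)c(OCC=C)c2OCC=C)CO | intermediate
30 | caffeic acid | O=C(O)/C=C/c1ccc(O)c(O)c1 | starting material
31 | prop-2-en-1-yl (2E)-3-[3,4-bis(prop-2-en-1-yloxy)phenyl]prop-2-enoate | C=CCOC(=O)/C=C/c1ccc(OCC=C)c(OCC=C)c1 | intermediate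
32 | (2E)-3-[3,4-bis(prop-2-en-1-yloxy)phenyl]prop-2-enoic acid | O=C(O)/C=C/c1ccc(OCC=C)c(OCC=C)c1 | intermediate
33 | prop-2-en-1-yl (5R,8S)-8-[(2S,6R)-7-({(2E)-3-[3,4-bis(prop-2-en-1-yloxy)phenyl]prop-2-enoyl}oxy)-6-methylheptan-2-yl]-5-methyl-3,4-bis(prop-2-en-1-yloxy)-5,6,7,8-tetrahydronaphthalene-2-carboxylate | C[C@H](CCC[C@H](C)[C@@H]1CC[C@@H](C)c2c1cc(C(=O)OCC=C)c(OCC=C)c2OCC=C)COC(=O)/C=C/c1ccc(OCC=C)c(OCC=C)c1 | intermediate
34 | (5R,8S)-8-[(2S,6R)-7-{[(2E)-3-(3,4-dihydroxyphenyl)prop-2-enoyl]oxy}-6-methylheptan-2-yl]-3,4-dihydroxy-5-methyl-5,6,7,8-tetrahydronaphthalene-2-carboxylic acid | C[C@H](CCC[C@H](C)[C@@H]1CC[C@@H](C)c2c1cc(C(=O)O)c(O)c2O)COC(=O)/C=C/c1ccc(O)c(O)c1 | target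

## Step count and least certain steps

Total: 23 steps. Longest linear sequence: 17 steps (1, 3, 4, 5, 6, 7, 8, 9, 13, 14, 15, 16, 17, 18, 19, 22, 23).

**Step 8 (key step).** The most likely failure is that the aryne is consumed before the hindered tether folds onto it. This could happen by capture with fluoride or acetonitrile, by [2+2] addition to the alkene, or after fluoride has removed the benzylic silyl group. The fallback sets out from 9 and forms the same C1–C8a bond by carbopalladation. The carbamate of 9 is cleaved as in step 7 (DBU, Et2NH) to the phenol F1, which is triflated with PhNTf2 to the aryl triflate F2 without the silylation of step 6. An intramolecular Mizoroki–Heck reaction (Pd(OAc)2, dppp, K2CO3, DMF, 90 °C) then closes ring B, and β-hydride elimination toward a C11 methyl group returns the route to 16. The same half-chair preference should again place the isopropenyl group cis to the C4 oxygen.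

**Step 16.** Two processes threaten it. One is loss of a C3 proton from the benzylic cation, which gives the dihydronaphthalene. The other is delivery of methyl from the aluminium alkoxide on the face of the departing oxygen, which would erode the 1,4-trans selectivity. The fallback replaces the cation by a stereospecific nickel-catalysed cross-coupling and sets out from 24. The primary hydroxyl is silylated selectively (TBSCl, imidazole) to give F3, and the benzylic hydroxyl is methylated (NaH, MeI) to the methyl ether F4. Kumada coupling with MeMgI under zerovalent nickel catalysis (Ni(cod)2, DPEphos, toluene) replaces the methoxy group by methyl with inversion, which turns the cis ether into the trans methyl compound F5. Desilylation with Bu4NF returns the route to 25.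

**Step 9.** The hindered, branched 1,1-disubstituted alkene may undergo hydrocupration slowly, and the catalyst may not fully override the C1 centre, giving poor facial selectivity at C11. The fallback sets C11 by asymmetric hydrogenation with a coordinating hydroxyl group and sets out from 16. Allylic oxidation of the methyl group (SeO2, tBuOOH) gives the 2-substituted allylic alcohol F6. Hydrogenation with a chiral iridium phosphine–oxazoline catalyst of the type [Ir(cod)(PHOX)]BArF gives the saturated alcohol F7. Iodination (I2, PPh3, imidazole) gives F8, and zinc insertion (Zn, LiCl, THF) gives the alkylzinc iodide F9. Negishi coupling of F9 with 21 (Pd(PPh3)4) returns the route to 22.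

**Step 4.** The twisted aryl group and the alkyl chain may be differentiated less well than in simple aryl ketones, so the enantioselectivity may be low, and the carbamoyl group may shift to the new alkoxide during work-up. The fallback is a resolution and sets out from 7. Reduction with NaBH4 gives the racemic alcohol F10. Acylative kinetic resolution (benzotetramisole catalyst, propanoic anhydride, iPr2NEt) converts the (R)-enantiomer into the propanoate F11 and leaves the (S)-alcohol, which is 8.

**Step 18.** The C16 borate ester may be converted into the primary bromide, and the hindered C5 ether may cleave incompletely. The fallback makes the bromide deliberately and forms the ester bond by carboxylate alkylation, setting out from 27. Treatment with BBr3 at room temperature gives the bromo catechol acid F12. Allylation as in step 19 gives F13. Displacement of bromide from F13 by the caesium salt of 32 (Cs2CO3, DMF, 50 °C) returns the route to 33.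

## Further compounds

F1 | step 8 | 2-[(1S)-1-(tert-butyldimethylsilyloxy)-5-methylhex-4-en-1-yl]-3,4-dimethoxyphenol | CC(C)=CCC[C@H](O[Si](C)(C)C(C)(C)C)c1c(O)ccc(OC)c1OC
F2 | step 8 | 2-[(1S)-1-(tert-butyldimethylsilyloxy)-5-methylhex-4-en-1-yl]-3,4-dimethoxyphenyl trifluoromethanesulfonate | CC(C)=CCC[C@H](O[Si](C)(C)C(C)(C)C)c1c(OS(=O)(=O)C(F)(F)F)ccc(OC)c1OC
F3 | step 16 | C16 tert-butyldimethylsilyl ether of 24 (C4 hydroxyl free) | C[C@H](CCC[C@H](C)[C@@H]1CC[C@H](O)c2c1ccc(OC)c2OC)CO[Si](C)(C)C(C)(C)C
F4 | step 16 | C4 methyl ether of F3 | C[C@H](CCC[C@H](C)[C@@H]1CC[C@H](OC)c2c1ccc(OC)c2OC)CO[Si](C)(C)C(C)(C)C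
F5 | step 16 | C16 tert-butyldimethylsilyl ether of 25 | C[C@H](CCC[C@H](C)[C@@H]1CC[C@@H](C)c2c1ccc(OC)c2OC)CO[Si](C)(C)C(C)(C)C
F6 | step 9 | 2-[4-(tert-butyldimethylsilyloxy)-5,6-dimethoxy-1,2,3,4-tetrahydronaphthalen-1-yl]prop-2-en-1-ol (ring configuration as in 16) | C=C(CO)[C@@H]1CC[C@H](O[Si](C)(C)C(C)(C)C)c2c1ccc(OC)c2OC
F7 | step 9 | 2-[4-(tert-butyldimethylsilyloxy)-5,6-dimethoxy-1,2,3,4-tetrahydronaphthalen-1-yl]propan-1-ol (configurations at C1, C4 and C11 as in 17) | OC[C@H](C)[C@@H]1CC[C@H](O[Si](C)(C)C(C)(C)C)c2c1ccc(OC)c2OC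
F8 | step 9 | primary iodide from F7 (configurations as in 17) | IC[C@H](C)[C@@H]1CC[C@H](O[Si](C)(C)C(C)(C)C)c2c1ccc(OC)c2OC
F9 | step 9 | alkylzinc iodide from F8 (configurations as in 17) | I[Zn]C[C@H](C)[C@@H]1CC[C@H](O[Si](C)(C)C(C)(C)C)c2c1ccc(OC)c2OC
F10 | step 4 | racemic 2-(1-hydroxy-5-methylhex-4-en-1-yl)-3,4-dimethoxyphenyl propan-2-ylcarbamate | CC(C)=CCCC(O)c1c(OC(=O)NC(C)C)ccc(OC)c1OC
F11 | step 4 | 2-[(1R)-5-methyl-1-(propanoyloxy)hex-4-en-1-yl]-3,4-dimethoxyphenyl propan-2-ylcarbamate | CC(C)=CCC[C@@H](OC(=O)CC)c1c(OC(=O)NC(C)C)ccc(OC)c1OC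
F12 | step 18 | (5R,8S)-8-[(2S,6R)-7-bromo-6-methylheptan-2-yl]-3,4-dihydroxy-5-methyl-5,6,7,8-tetrahydronaphthalene-2-carboxylic acid | C[C@H](CCC[C@H](C)[C@@H]1CC[C@@H](C)c2c1cc(C(=O)O)c(O)c2O)CBr
F13 | step 18 | prop-2-en-1-yl (5R,8S)-8-[(2S,6R)-7-bromo-6-methylheptan-2-yl]-5-methyl-3,4-bis(prop-2-en-1-yloxy)-5,6,7,8-tetrahydronaphthalene-2-carboxylate | C[C@H](CCC[C@H](C)[C@@H]1CC[C@@H](C)c2c1cc(C(=O)OCC=C)c(OCC=C)c2OCC=C)CBr
A1 | alternative 1 | methyl 5-methyl-2-oxo-8-(prop-1-en-2-yl)cyclodeca-3,9-diyne-1-carboxylate (5,8-configuration as in A2) | C=C(C)[C@@H]1CC[C@@H](C)C#CC(=O)C(C(=O)OC)C#C1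
A2 | alternative 1 | methyl 3-hydroxy-5-methyl-8-(prop-1-en-2-yl)-5,6,7,8-tetrahydronaphthalene-2-carboxylate (trans) | C=C(C)[C@@H]1CC[C@@H](C)c2c1cc(C(=O)OC)c(O)c2
A3 | alternative 2 | 1-ethenyl-5,6-dimethoxy-4-methyl-1,2,3,4-tetrahydronaphthalene (1,4-trans) | C=C[C@@H]1CC[C@@H](C)c2c1ccc(OC)c2OC
A4 | alternative 2 | trans tetralin with complete C11–C16 chain, C13–C14 double bond and C16 silyl ether | C[C@H](/C=C/C[C@H](C)[C@@H]1CC[C@@H](C)c2c1ccc(OC)c2OC)CO[Si](C)(C)C(C)(C)C
A5 | alternative 3 | methyl 4,5-dimethoxy-2-oxo-2H-pyran-3-carboxylate bearing at C6 the open chain with the C1 ethynyl group and the C16 silyl ether (configurations at C1, C4, C11 and C15 as in A6) | C[C@H](CCC[C@H](C)[C@@H](C#C)CC[C@@H](C)c1oc(=O)c(C(=O)OC)c(OC)c1OC)CO[Si](C)(C)C(C)(C)C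
A6 | alternative 3 | methyl ester, dimethyl ether and C16 silyl ether of the target acid-alcohol | C[C@H](CCC[C@H](C)[C@@H]1CC[C@@H](C)c2c1cc(C(=O)OC)c(OC)c2OC)CO[Si](C)(C)C(C)(C)C
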